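At the 3.00 h reading the dawn flask holds Z at 44.8 % and D at 2.3 % of the charge, so the excess of Z over D, (Z − D)/(Z + D), already stands near 90.2 %. What we want to know is where J stops it.

in all of them: D 0.050 M; Z 0.050 M

| run | J | G | remark | time |
|---|---|---|---|---|
| dawn | 1.1 equiv | 2.5 mol% | the very flask that is asked about, followed so far |  |
| autumn | 1.1 equiv | 5 mol% | run made earlier |  |
| flask | 1.10 equiv | 2.5 mol% |  | 15 h |

- dawn (time / h: Z / %, D / %, E / %): 0.250: 47.3, 18.8, 31.7; 0.500: 47.0, 8.1, 41.0; 1.33: 45.9, 3.7, 46.2; 3.00: 44.8, 2.3, 47.9
- autumn (time / h: Z / %, D / %, E / %): 0.833: 45.1, 3.8, 46.8; 2.00: 44.2, 1.8, 47.2; 4.00: 44.1, 1.9, 47.6; 6.00: 43.8, 2.9, 47.5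

(standard deviation of a reading: 0.5 percentage points)

1. whether the excess of Z over D among what is left of the two reaches 80 % by 15 h (no / yes)
2. the highest excess of Z over D among what is left of the two up to 15 h

- L is single-handed; D and Z are mirror images of each other, charged as a racemate, each of them at the stated concentration
- what may be going on: J -> Q; J + L + Z -> L + X; G -> L; J + L + D -> L + E

We build the flask one step at a time, in fractions of the D and Z charged together, of which D is 0.5. With J + L + D as the one step, J at 55.0 % is more than D, so D goes and the excess ends at 100 %.

Now we add J + L + Z. The logarithm of start over rest for D, divided by the same for Z, is the selectivity factor, and the reading gives s = 28.0. Twice D then equals twice Z raised to the power s. If J were spent to the last, 45.0 % of the charge would stay unreacted. So we guess D, take Z as the remainder, get a new D and put it back. After two rounds the excess is 94.8 %.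

Last comes J → Q. The autumn flask had turned over 54.0 % by 4.00 h, so on that reading J lost 1 percentage point of the charge to Q, a rough figure from readings with a scatter of 0.5 points. The dawn flask has 2.5 mol% of G against 5 mol%, so we let J stand twice as long and double the loss. Spendable J, the part of the charge J can still turn over after its loss to Q, is then 53.0 %. Two rounds from the D read at 3.00 h give 90.0 %, above the 80 % wanted.

The forecast says yes and 91 %, and it reasons that “With half the catalyst, dawn loses roughly twice as much J to Q”. Its figure lies 1 point above ours.

The flask gives yes and a top of 89.7 %, passing 80 % at 0.922 h.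

    J → Q (k = 0.00160 min⁻¹)
    J + L + Z → L + X (k = 110 L² mol⁻² min⁻¹)
    G → L (k = 0.160 min⁻¹)
    J + L + D → L + E (k = 2800 L² mol⁻² min⁻¹)

In the dawn flask J, the limiting reagent, is first to run out, standing at 0 % at 15.0 h with Q at 0.00180 M. Spendable J on the dawn flask thus comes to 53.2 % of the charge, where we reckoned 53.0 %. On the autumn flask spendable J is 54.0 %, and the same two rounds give 91.6 %; its excess read at 2.00 h, a reading these rounds did not use, was 92.2 %.

The numbers in the tables are calculated for substances that don't exist, and the scatter is random.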